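The readings are simulated for substances that don't exist, and the scatter is random.

The pitfall in the flask asked about, Tuesday's, is to call E an excess and hold [E] at its charge. Each Z that reacts takes one E with it, so [E] falls from 0.640 M towards 0.320 M, half of that charge.

| flask | Z | E | remark | time |
|---|---|---|---|---|
| Tuesday's | 0.32 M | 0.64 M | the very flask that is asked about, followed so far |  |
| Friday's | 0.64 M | 0.64 M | run made earlier |  |
| flask | 0.32 M | 0.640 M |  | 80 min |

| run | time / min | L / % | Z / % |
|---|---|---|---|
| Tuesday's | 2.00 | 14 | 87 |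
| Tuesday's | 6.00 | 27 | 68 |
| Tuesday's | 10.0 | 41 | 57 |
| Tuesday's | 15.0 | 55 | 42 |
| Friday's | 8.00 | 33 | 66 |
| Friday's | 15.0 | 52 | 53 |
| Friday's | 25.0 | 61 | 43 |
| Friday's | 30.0 | 68 | 38 |

(each reading ± 2 percentage points)

1. equivalents of E to Z, everything else as given, that leave most L at 80 min
2. the amount of L then, in percent of the Z charged
3. the amount of L with the amounts as given

- the analysis behind the earlier runs scatters by 2 percentage points, standard deviation
- a reading or a percentage of L counts all its forms, free or not

Freeze the gap [E] − [Z] instead, since it stays at 0.320 M while each Z uses one E. Rate = k[Z][E] then integrates to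

[E]/[Z] = (charged ratio) × exp(k × gap × t).

Tuesday's reading of Z, 42% at 15.0 min, means [Z] = 0.134 M and [E] = 0.454 M. That gives the rate constant k = 0.109 M⁻¹ min⁻¹, a value read from one reading, with its scatter.

Now the ladder, fastest first:

Start, [E] at its charge: 1/(k[E]) = 14.3 min.

Tail, [E] near the gap, where Z decays pseudo-first-order: 1/(k × gap) = 28.6 min, twice as long.

Asked time: 80 min, or 2.80 tail times.

Last rung, unsized: any loss of L. Z and L together read 97.0% on Tuesday at 15.0 min and 106% on Friday at 30.0 min, either side of the whole charge, so these runs give this rung no number.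

At 80 min the ratio is 32.9, and [Z] = gap/(ratio − 1), so I expect 3.14% of Z left and L near 96.9%, less that unsized loss.

The forecast gives L 89% as charged, below my figure, and 90% at 2.3 equiv, calling it “The optimum is therefore broad”.

The flask gives L 93.3% as charged, and 95.7% at 2.82 equiv.

    Z + E → L + J (k = 0.0980 M⁻¹ min⁻¹)
    E + L → Q + J (k = 0.0340 M⁻¹ min⁻¹)
    Z → D (k = 5.90 × 10⁻⁵ min⁻¹)
    G ⇌ L, rate k4*(cs4 - [L]) while solid is left; crystals form when [L] > cs4 (solubility = 6.20 mM, k = 11.0 min⁻¹)

In this flask Z stands at 4.34% at 80.0 min, and the gap has gone from 0.320 M to 0.313 M. Now take the neighbouring flask, the same as this one but with 0.16 M of E, charged below Z. The gap turns round: [Z] − [E] = 0.160 M, and the same k makes [Z]/[E] reach 8.11 at 80 min. So [E] = 0.0225 M, which is 14.1% of its charge, with Z at 57.0%. At 80.0 min that neighbouring flask holds E at 16.4% of its charge, Z at 58.2% and L at 41.1%.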